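The numbers in the tables were computed from invented constants; noise was put on by code.

Every Z charged stands at any moment as Z, J, Q, G or D, with one D counting as two, so the percentages of the Z charged close at 100. We keep the books on Z.

| flask | Z | E | X | remark | time |
|---|---|---|---|---|---|
| ash | 39 mM | 29 mM | 35.1 mM | run made earlier |  |
| oak | 39 mM | 120 mM | 35.1 mM | run made earlier |  |
| flask | 39 mM | 58.5 mM | 35.1 mM |  | 15 d |

| run | time / d | Q / % | G / % |
|---|---|---|---|
| ash | 0.500 | 0.3 | 2.6 |
| ash | 1.25 | 1.9 | 6.9 |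
| ash | 2.50 | 2.4 | 11.2 |
| ash | 4.00 | 2.9 | 14.0 |
| ash | 5.00 | 2.9 | 15.7 |
| ash | 8.00 | 4.6 | 21.9 |
| ash | 10.0 | 5.3 | 22.6 |
| oak | 1.25 | 5.1 | 5.5 |
| oak | 2.50 | 9.7 | 10.5 |
| oak | 4.00 | 12.9 | 14.7 |
| oak | 5.00 | 14.9 | 15.1 |
| oak | 6.00 | 16.4 | 17.9 |
| oak | 8.00 | 17.8 | 19.3 |
| oak | 10.0 | 19.4 | 20.3 |

(scatter of a reading: 0.5 percentage points)

- a species is counted by the Z in it: one D counts as two
- reactions considered so far: Z <-> J; E + J -> Q; X + J -> G; 2 Z -> D

- ratio of Q to G at 5.0 h
- ratio of Q to G at 15 d
- which of Q and G there is more of at 15 d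

Z leaves by two accounts: in pairs to D, or through J to Q or G, where E and X compete for the same J. The first entry is the split of J between Q and G. We read it from the oak run at 10.0 d, with E and X taken at their means over the run:

Q over G = 0.956
mean E over mean X = 3.73
quotient = 0.256

This quotient is the selectivity factor, the Q formed per G formed at equal E and X. The ash run, with a quarter of oak's E, gives a reading of 0.257 the same way, so we take Q over G as the factor times E over X.

Our ledger for the flask:

Q over G at 5.0 h, from the charges: 0.427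
Q plus G at 15 d, entered from oak's total at 10.0 d: 39.7%
Q over G with mean E and X: 0.485
Q 13.0%, G 26.7%, left for Z, J and D 60.3%

That total is a stand-in: the flask has less E than oak but runs longer.

The forecast gave 0.43 (0.38 to 0.48) at 5.0 h and 0.48 (0.43 to 0.54) at 15 d, with G ahead, and said that the dimer “caps the yields but leaves the ratio unchanged”.

The flask gives 0.418 at 5.0 h and 0.468 at 15 d, with G ahead at 25.2% against Q at 11.8%, while D holds 53.9% and Z 9.10%.

    Z ⇌ J (K = 0.00320, k = 1.50 × 10⁻⁴ s⁻¹)
    E + J → Q (k = 0.00173 M⁻¹ s⁻¹)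
    X + J → G (k = 0.00694 M⁻¹ s⁻¹)
    2 Z → D (k = 4.04 × 10⁻⁵ M⁻¹ s⁻¹)

In the flask J falls back 150 times as fast as it goes on at 3.18 d; at 15.0 d it goes to G 1.9 times as fast as to Q, and the selectivity factor with the E and X then left gives 1.83 for that comparison. The neighbouring flask with 150 mM of E, where the factor gives 1.09 from the charges, shows 1.07 at 5.0 h and ends with Q at 26.2% against G at 22.2%.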